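## Structural features

The target is 3-[(S)-2-acetoxypropyl]-2-hydroxy-5,6,8-trimethoxy-1,4-naphthoquinone: a quinonoid ring A (C1 to C4) fused through C4a and C8a to a benzenoid ring B (C5 to C8). Ring A carries an enolic hydroxyl on C2 and a three-carbon chain on C3; ring B carries methoxy groups on C5, C6 and C8 and one hydrogen on C7. The only stereocentre is the acetoxy-bearing carbon of the side chain, (S)-configured, with no stereogenic neighbour, so it is best bought and carried through untouched. Fragile points are the secondary acetate (lost to alkoxide), the acidic vinylogous-acid hydroxyl on C2 (it competes in acylations), the quinone (nucleophiles, reductants) and ring B, whose para-related C5 and C8 methoxy groups invite oxidative demethylation by strong oxidants. The real difficulty is regiochemical: the OH/alkyl pair on C2/C3 must be placed in one sense relative to the unsymmetrical methoxy pattern of ring B, and the quinone level must be reached without an oxidant that attacks ring B. The key step exploits the fact that each fusion carbon bears exactly one ring-A carbon (C8a–C1 and C4a–C4). The C4a–C8a edge can therefore be an aryne inserted into the C(=O)–CH2 bond of a β-keto ester, which brings in C1, C2, C3, C4 and the side chain in one operation.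

## Logic of the disconnections

**20 to 18.** The acetyl C–O bond of the side chain is cut. The acetate cannot survive the methoxide needed to close ring A, so it has to be the last group introduced. The gain is that all earlier steps are free of a base-labile ester. The demand is acylation of a secondary alcohol next to the more acidic C2 hydroxyl; this is met by acylating both (19) and releasing the C2 ester, which is a vinylogous anhydride and far more labile.

**18 to 17.** The O–Si bond is cut. The silyl ether keeps the side-chain oxygen from adding to the C4 ketone of 15 (a five-membered lactol) and from interfering in the condensation. The forward step must remove silicon without touching quinone, methoxy groups or the C–O bond of the stereocentre.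

**17 to 15.** The C2–C3 bond is cut and the oxygen on C1 is removed. This opens ring A to a benzene with two ortho arms, in which C3 is α to a ketone and C2 is an ester carbon, the natural polarity for a Claisen condensation. The oxidation at C1 is left to air at the stage of 16, whose anion is the only species present that oxygen attacks. The bicyclic quinone is reduced to a monocyclic arene. The forward step needs the ketone enolate to attack the ester in a six-membered closure and the oxidation to stop at the hydroxyquinone.

**15 to 7 and 13.** The C8a–C1 and C4a–C4 bonds are cut. C1 and C4 are the α-carbon and the ketone carbon of a β-keto ester and are bonded to each other in 13, so 15 is the formal insertion of the aryne 14 (from 7) into that bond. This is the convergent point: two fragments of similar size, two skeletal bonds, no ring and no stereocentre. The forward step must send the enolate carbon to C8a and the acyl group to C4a, and the silyl ether must tolerate fluoride.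

**7 to 4.** The C–Si and O–S bonds are cut, leading through 6 and 5 to a bromophenol. The ortho relationship of silicon and triflate is secured by a 1,3-shift of silicon from oxygen to the carbon that carried bromine. The demand is clean bromine–lithium exchange at low temperature, with triflation before the ortho-silyl phenoxide can do anything else.

**4 to 3 to 1.** The C–Br bond is cut, then the phenolic C–O bond is traced to the formyl C–C bond of 1 (through 2). 1 is purchasable and already has the full oxygenation pattern of ring B. In 3 only one position ortho to the hydroxyl is free, so the position of bromine (later C4a) is fixed. The forward bromination must not oxidise the electron-rich phenol.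

**13 to 10 and 11.** The bond between the ketone carbon and the ester α-carbon is cut (through 12). It is the same bond that the aryne later enters. The acyl donor is the N-methoxy-N-methylamide 10, so the enolate adds once only.

**10 to 9 to 8.** The O–Si bond, then the amide C–N bond, are cut back to the lactone. This ordering is a deliberate change from adding the ester enolate directly to 8. A free 6-hydroxy-3-oxo ester closes to a lactol and dehydrates to an alkylidene tetrahydrofuran; here the alcohol is silylated before the keto group exists. The only demand is to silylate 9 promptly, before it relactonises.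

## Other disconnections considered

**Alternative 1: Diels–Alder construction of ring B.** The cut is through C4a–C5 and C8–C8a. Ring A comes first as the quinone A2 (2-[(S)-2-acetoxypropyl]-3-methoxy-1,4-benzoquinone) and ring B is added as the diene A3 (1,3,4-trimethoxy-1-(trimethylsilyloxy)buta-1,3-diene). Forward, the unsubstituted C=C of A2 takes up A3, the ketene-acetal carbon loses methoxytrimethylsilane, and tautomerisation gives the triol A1 (3-[(S)-2-acetoxypropyl]-2,5,6-trimethoxynaphthalene-1,4,8-triol).
- In its favour: the sense of addition rests on a well-understood polarisation. The C2 methoxy group deactivates the C4 carbonyl as a vinylogous ester, so the nucleophilic diene terminus should go to C4a. This is a firmer basis for regiocontrol than the balance of effects in 14, and on this point the alternative is the better plan. It equals the chosen route in convergence and in bonds formed in the key step, and it carries the acetate from the start.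
- Against it: A1 arrives in the wrong oxidation and methylation state. The C8 oxygen is a free phenol, C2 carries OMe where 20 has OH, and ring A is a hydroquinone. Three corrections follow: reoxidation, methylation of a peri-hydroxyl hydrogen-bonded to C1=O, and hydrolysis of the C2 vinylogous ester, which threatens the acetate. A2 is a chiral, fully substituted quinone needing several steps, and A3 is hydrolytically sensitive.
- Comparison: both key steps are mechanistically sound. The chosen plan takes the correct ring-B oxygenation from a purchased arene, whereas this one has to repair it; the alternative would be clearly longer.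

**Alternative 2: Ring-closing metathesis with oxidation to the quinone.** The cut is the C2=C3 double bond. The precursor A5 ((4S)-4-(tert-butyldimethylsilyloxy)-1-[2-(2-ethoxy-1-hydroxyprop-2-en-1-yl)-3,5,6-trimethoxyphenyl]-2-methylidenepentan-1-ol) carries a 1-ethoxyvinyl carbinol arm on C8a and a 1,1-disubstituted vinyl carbinol arm on C4a. Forward, RuCl2(=CHPh)(PCy3)(H2IMes) (second-generation Grubbs catalyst) would expel ethylene and close ring A to the diol A4 (3-[(S)-2-(tert-butyldimethylsilyloxy)propyl]-2-ethoxy-5,6,8-trimethoxy-1,4-dihydronaphthalene-1,4-diol). Oxidation of both carbinols and hydrolysis of the enol ether would then lead to 17, so the configuration at C1 and C4 is irrelevant.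
- In its favour: the key step is neutral, so silyl ether and stereocentre are as safe as in the chosen plan (equal). The C2 oxygen and the C3 chain are placed unambiguously within ring A.
- Against it: the olefin to be formed is tetrasubstituted and one partner is an enol ether, which gives a heteroatom-stabilised ruthenium carbene that turns over slowly. The regiochemical problem is moved, not solved: the two different arms must be attached one at a time to the correct ortho positions of the trimethoxybenzene.
- Comparison: the end game (desilylation, acetylation) is the same, so nothing is gained there. Neither plan needs a strong oxidant near ring B (equal). A5 has to be built linearly, whereas the aryne insertion joins two simple fragments with two C–C bonds, so the alternative is worse in step economy.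

**Alternative 3: Photochemical Wolff ketene and siloxyalkyne benzannulation.** The cuts are C1–C2, C3–C4 and C4–C4a. Ring A is assembled from the diazoketone A7 (2-diazo-1-(2,4,5-trimethoxyphenyl)ethan-1-one) and the siloxyalkyne A8 ((S)-2-(tert-butyldimethylsilyloxy)-5-(triisopropylsilyloxy)pent-4-yne). Forward, irradiation converts A7 by Wolff rearrangement into an arylketene; [2+2] addition to A8 gives a 4-arylcyclobutenone, which opens and electrocyclises onto the arene to give the naphthol A6 (3-[(S)-2-(tert-butyldimethylsilyloxy)propyl]-4-hydroxy-5,6,8-trimethoxy-2-(triisopropylsilyloxy)naphthalene).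
- In its favour: regiochemistry is unambiguous. The aryl group of A7 has only one free ortho position, and the polarity of the ynol ether fixes oxygen on C2 and the chain on C3. On regiocontrol this alternative is better than the chosen plan. It is equally convergent and forms three bonds and the ring in one step, which is better in bonds per step.
- Against it: C1 of A6 still bears hydrogen, so the quinone must be made by oxidising a naphthol in the presence of ring B, whose C5/C8 para-dimethoxy pair is itself a quinone precursor. The chosen plan avoids this because C1 is oxidised by air at the enolate stage. A8 needs several steps, photolysis limits scale, and two silyl groups must be removed in a defined order.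
- Comparison: both plans leave ring B intact and take the stereocentre from the chiral pool. The pericyclic cascade is intrinsically regiospecific and the aryne insertion is not. The alternative is longer by the synthesis of A8 and by the extra oxidation and desilylation.

Key step: step 7

Remark on the chemistry: atom labels C1 to C8a follow the 1,4-naphthoquinone numbering of the target; on that basis the triflate-bearing carbon of 7 becomes C8a and its silyl-bearing carbon C4a, and 8 is assumed to be bought as the (S)-enantiomer of high enantiomeric purity.

## Route

Step 1
Reactants: 1 2,4,5-trimethoxybenzaldehyde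
Product: 3 2,4,5-trimethoxyphenol, via 2,4,5-trimethoxyphenyl formate 2 (not isolated)
Conditions: mCPBA, CH2Cl2, 0 °C → rt; then MeOH, conc. HCl (cat.), N2, rt
Reagents that add atoms: 3-chloroperoxybenzoic acid (mCPBA), O=C(OO)c1cccc(Cl)c1
Why: Baeyer–Villiger (Dakin-type) oxidation in which the electron-rich aryl group migrates in preference to hydride; the aryl formate is cleaved by acid-catalysed methanolysis, which keeps the oxidisable phenol protonated.

Step 2
Reactants: 3 2,4,5-trimethoxyphenol
Product: 4 2-bromo-3,4,6-trimethoxyphenol
Conditions: NBS (1.0 equiv), CH2Cl2, −78 → 0 °C, dark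
Reagents that add atoms: N-bromosuccinimide, O=C1CCC(=O)N1Br
Why: Electrophilic aromatic bromination directed by the hydroxyl group; the para position is blocked and only one ortho position is free, while the other ring CH lies between two methoxy groups and is meta to the hydroxyl. Anhydrous, cold conditions disfavour oxidative demethylation.

Step 3
Reactants: 4 2-bromo-3,4,6-trimethoxyphenol
Product: 7 3,4,6-trimethoxy-2-(trimethylsilyl)phenyl trifluoromethanesulfonate, via (2-bromo-3,4,6-trimethoxyphenoxy)trimethylsilane 5 (not isolated), via lithium 3,4,6-trimethoxy-2-(trimethylsilyl)phenoxide 6 (not isolated)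
Conditions: HMDS, THF, 65 °C, then evaporation; n-BuLi, THF, −100 → −80 °C; Tf2O, −100 → −80 °C; aq. NaHCO3
Reagents that add atoms: hexamethyldisilazane, C[Si](C)(C)N[Si](C)(C)C; trifluoromethanesulfonic anhydride, O=S(=O)(OS(=O)(=O)C(F)(F)F)C(F)(F)F
Why: O-silylation, bromine–lithium exchange and 1,3-migration of silicon from oxygen to carbon (retro-Brook rearrangement), driven by formation of the phenoxide, which is trapped as the triflate. This is the standard entry to ortho-silylaryl triflates.

Step 4
Reactants: 8 (S)-γ-valerolactone
Product: 9 (S)-4-hydroxy-N-methoxy-N-methylpentanamide
Conditions: MeNH(OMe)·HCl, i-PrMgCl, THF, −20 → 0 °C; aq. NH4Cl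
Reagents that add atoms: N,O-dimethylhydroxylamine hydrochloride, CNOC.Cl
Why: Aminolysis of the lactone by the chloromagnesium amide (Weinreb amide formation); only the acyl C–O bond is broken, so the (S) centre is retained. The crude product is used at once to avoid relactonisation.

Step 5
Reactants: 9 (S)-4-hydroxy-N-methoxy-N-methylpentanamide
Product: 10 (S)-4-(tert-butyldimethylsilyloxy)-N-methoxy-N-methylpentanamide
Conditions: TBSCl, imidazole, DMF, rt
Reagents that add atoms: tert-butyldimethylsilyl chloride, CC(C)(C)[Si](C)(C)Cl
Why: Standard silylation of a secondary alcohol at oxygen; protecting before the ketone is made means no hydroxy keto ester, and hence no lactol, ever forms.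

Step 6
Reactants: 10 (S)-4-(tert-butyldimethylsilyloxy)-N-methoxy-N-methylpentanamide; 11 methyl acetate
Product: 13 methyl (S)-6-(tert-butyldimethylsilyloxy)-3-oxoheptanoate, via methyl acetate lithium enolate 12 (not isolated)
Conditions: LiN(i-Pr)2 (2.5 equiv), 11 (2.5 equiv), THF, −78 °C; then 10, −78 → −30 °C; aq. NH4Cl
Reagents that add atoms: none
Why: Claisen-type acylation of an ester enolate by an N-methoxy-N-methylamide; the chelated tetrahedral intermediate prevents a second addition and collapses to the β-keto ester on work-up.

Step 7
Reactants: 7 3,4,6-trimethoxy-2-(trimethylsilyl)phenyl trifluoromethanesulfonate; 13 methyl (S)-6-(tert-butyldimethylsilyloxy)-3-oxoheptanoate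
Product: 15 methyl 2-{2-[(S)-4-(tert-butyldimethylsilyloxy)pentanoyl]-3,4,6-trimethoxyphenyl}acetate, via 3,4,6-trimethoxybenzyne 14 (not isolated)
Conditions: CsF (2.5 equiv), 7 (1.3 equiv), MeCN, 80 °C
Reagents that add atoms: none
Why: Fluoride attacks the silicon of 7 and loss of triflate gives the aryne 14, while CsF also deprotonates the doubly activated CH2 of 13; this is the known fluoride-induced acyl-alkylation of arynes by β-keto esters (aryne σ-bond insertion). The enolate carbon adds to C8a, the aryl anion formed at C4a adds to the neighbouring ketone in a 4-exo-trig step, and the strained benzocyclobutenoxide fragments (retro-aldol) so that the acyl group ends on C4a and an ester-stabilised benzylic anion at C1 is protonated. The four-membered ring is transient, so no ring is closed in the product and no stereocentre is formed; the (S) centre is remote from every reacting atom and cannot epimerise. The selectivity needed is the sense of addition to an aryne flanked by methoxy groups on both sides. Three substrate features point the same way: the C5 methoxy group is forced by its C6 neighbour to turn its methyl group towards C4a or out of the ring plane and so shields that carbon; an aryl anion at C4a has one ortho and two meta methoxy groups, against one ortho, one meta and one para for an anion at C8a; and a twisted C5 methoxy group acts as a purer σ-acceptor. The enolate carbon should therefore prefer C8a, but the bias is modest, so the isomer with the two arms exchanged is to be expected and removed by chromatography, and the constitution of 15 is to be confirmed by NOE contacts (ArCH2 to the C8 methoxy group, that group to H-7). Simple α-arylation and O-arylation are limited by anhydrous MeCN at 80 °C, where acyl transfer outruns protonation, and the alkyl silyl ether should tolerate CsF because fluoride is consumed by the more electrophilic aryl–silicon bond.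

Step 8
Reactants: 15 methyl 2-{2-[(S)-4-(tert-butyldimethylsilyloxy)pentanoyl]-3,4,6-trimethoxyphenyl}acetate
Product: 17 3-[(S)-2-(tert-butyldimethylsilyloxy)propyl]-2-hydroxy-5,6,8-trimethoxy-1,4-naphthoquinone, via naphthalene-1,3-diol 16 (not isolated)
Conditions: NaOMe, MeOH, rt → 50 °C; then air (O2 balloon), rt; 1 M HCl
Reagents that add atoms: dioxygen, O=O
Why: Intramolecular Claisen (Dieckmann-type) condensation, a 6-exo-trig attack of the C3 ketone enolate on the C2 ester, gives the naphthalenediol 16. Its electron-rich anion is autoxidised at C1 to the hydroxyquinone, whose stabilised vinylogous carboxylate drives both events. No oxidant stronger than air meets ring B.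

Step 9
Reactants: 17 3-[(S)-2-(tert-butyldimethylsilyloxy)propyl]-2-hydroxy-5,6,8-trimethoxy-1,4-naphthoquinone
Product: 18 2-hydroxy-3-[(S)-2-hydroxypropyl]-5,6,8-trimethoxy-1,4-naphthoquinone
Conditions: 48% aq. HF, MeCN, 0 °C → rt
Reagents that add atoms: none
Why: Acidic fluoride cleavage of a secondary silyl ether at the Si–O bond, so the configuration at carbon is untouched; the acidic medium keeps the hydroxyquinone neutral and leaves the aryl methyl ethers alone.

Step 10
Reactants: 18 2-hydroxy-3-[(S)-2-hydroxypropyl]-5,6,8-trimethoxy-1,4-naphthoquinone
Product: 20 3-[(S)-2-acetoxypropyl]-2-hydroxy-5,6,8-trimethoxy-1,4-naphthoquinone (target), via C2-O-acetyl diacetate 19 (not isolated)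
Conditions: Ac2O (3 equiv), pyridine, DMAP (cat.), CH2Cl2, 0 °C → rt; then MeOH, rt; dilute HCl wash
Reagents that add atoms: acetic anhydride, CC(=O)OC(C)=O
Why: Nucleophile-catalysed acetylation of both hydroxyl groups, then selective methanolysis. The C2 ester of 19 is a vinylogous mixed anhydride and is cleaved by methanol with the same catalyst at room temperature, whereas the secondary alkyl acetate is not. Acylation occurs at oxygen, so the (S) centre is unchanged.

## Compound list

1 | 2,4,5-trimethoxybenzaldehyde | COc1cc(OC)c(C=O)cc1OC | starting material
2 | 2,4,5-trimethoxyphenyl formate | COc1cc(OC)c(OC=O)cc1OC | intermediate (not isolated)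
3 | 2,4,5-trimethoxyphenol | COc1cc(OC)c(O)cc1OC | intermediate
4 | 2-bromo-3,4,6-trimethoxyphenol | COc1cc(OC)c(O)c(Br)c1OC | intermediate
5 | (2-bromo-3,4,6-trimethoxyphenoxy)trimethylsilane | COc1cc(OC)c(O[Si](C)(C)C)c(Br)c1OC | intermediate (not isolated)
6 | lithium 3,4,6-trimethoxy-2-(trimethylsilyl)phenoxide | [Li+].COc1cc(OC)c([O-])c([Si](C)(C)C)c1OC | intermediate (not isolated)
7 | 3,4,6-trimethoxy-2-(trimethylsilyl)phenyl trifluoromethanesulfonate | COc1cc(OC)c(OS(=O)(=O)C(F)(F)F)c([Si](C)(C)C)c1OC | intermediate
8 | (S)-γ-valerolactone [(S)-5-methyldihydrofuran-2(3H)-one] | C[C@H]1CCC(=O)O1 | starting material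
9 | (S)-4-hydroxy-N-methoxy-N-methylpentanamide | CON(C)C(=O)CC[C@H](C)O | intermediate
10 | (S)-4-(tert-butyldimethylsilyloxy)-N-methoxy-N-methylpentanamide | CON(C)C(=O)CC[C@H](C)O[Si](C)(C)C(C)(C)C | intermediate
11 | methyl acetate | COC(C)=O | starting material
12 | lithium enolate of methyl acetate (lithium 1-methoxyethen-1-olate) | [Li+].COC([O-])=C | intermediate (not isolated)
13 | methyl (S)-6-(tert-butyldimethylsilyloxy)-3-oxoheptanoate | COC(=O)CC(=O)CC[C@H](C)O[Si](C)(C)C(C)(C)C | intermediate
14 | 3,4,6-trimethoxybenzyne (3,4,6-trimethoxy-1,2-didehydrobenzene) | COC1=CC(OC)=C(OC)C#C1 | intermediate (not isolated)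
15 | methyl 2-{2-[(S)-4-(tert-butyldimethylsilyloxy)pentanoyl]-3,4,6-trimethoxyphenyl}acetate | COC(=O)Cc1c(OC)cc(OC)c(OC)c1C(=O)CC[C@H](C)O[Si](C)(C)C(C)(C)C | intermediate
16 | 2-[(S)-2-(tert-butyldimethylsilyloxy)propyl]-5,7,8-trimethoxynaphthalene-1,3-diol | COc1cc(OC)c2cc(O)c(C[C@H](C)O[Si](C)(C)C(C)(C)C)c(O)c2c1OC | intermediate (not isolated)
17 | 3-[(S)-2-(tert-butyldimethylsilyloxy)propyl]-2-hydroxy-5,6,8-trimethoxy-1,4-naphthoquinone | COc1cc(OC)c2c(c1OC)C(=O)C(C[C@H](C)O[Si](C)(C)C(C)(C)C)=C(O)C2=O | intermediate
18 | 2-hydroxy-3-[(S)-2-hydroxypropyl]-5,6,8-trimethoxy-1,4-naphthoquinone | COc1cc(OC)c2c(c1OC)C(=O)C(C[C@H](C)O)=C(O)C2=O | intermediate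
19 | 3-[(S)-2-acetoxypropyl]-5,6,8-trimethoxy-1,4-dioxo-1,4-dihydronaphthalen-2-yl acetate | COc1cc(OC)c2c(c1OC)C(=O)C(C[C@H](C)OC(C)=O)=C(OC(C)=O)C2=O | intermediate (not isolated)
20 | 3-[(S)-2-acetoxypropyl]-2-hydroxy-5,6,8-trimethoxy-1,4-naphthoquinone | COc1cc(OC)c2c(c1OC)C(=O)C(C[C@H](C)OC(C)=O)=C(O)C2=O | target

## Step count and least certain steps

Total step count: 10 (steps 1 to 3 for the aryne precursor, steps 4 to 6 for the keto ester, steps 7 to 10 in common). Longest linear sequence: 7 steps (1, 2, 3, 7, 8, 9, 10; the branch through steps 4 to 6 is equally long).

**Step 7 (key step).** The most likely failure is addition of the enolate to the other aryne carbon. Both aryne carbons carry an ortho methoxy group and the steric and inductive bias toward C8a is modest, so separation may be wasteful. Partial loss of the silyl ether to fluoride at 80 °C and protonation of the aryl anion before acyl transfer are secondary risks. The fallback fixes the regiochemistry through 4, in which the hydroxyl already sits on C8a and bromine on C4a; it sets out from 4 and 10 and returns at 15. Treatment of 4 with n-BuLi (2.1 equiv, THF, −78 °C; deprotonation, then bromine–lithium exchange) and acylation of the aryllithium with 10 gives (S)-4-(tert-butyldimethylsilyloxy)-1-(2-hydroxy-3,5,6-trimethoxyphenyl)pentan-1-one F1. Triflation (Tf2O, pyridine, CH2Cl2, 0 °C) gives 2-[(S)-4-(tert-butyldimethylsilyloxy)pentanoyl]-3,4,6-trimethoxyphenyl trifluoromethanesulfonate F2. Palladium-catalysed arylation of 1-methoxy-1-(trimethylsilyloxy)ethene, the silyl ketene acetal of methyl acetate (Pd2(dba)3, P(t-Bu)3, LiOAc, THF, 65 °C; zerovalent palladium inserts into the C–OTf bond), then gives 15.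

**Step 2.** The brominating agent may oxidise the very electron-rich para-methoxyphenol (oxidative demethylation toward a quinone) or brominate twice. The fallback replaces electrophilic halogenation by directed ortho-metalation; it sets out from 3 and returns at 7. Isopropyl isocyanate with catalytic Et3N converts 3 into 2,4,5-trimethoxyphenyl N-isopropylcarbamate F3. In-situ N-silylation (TBSOTf, TMEDA), lithiation with n-BuLi/TMEDA at −78 °C at the position between the carbamate and the methoxy group, and quenching with TMSCl give 3,4,6-trimethoxy-2-(trimethylsilyl)phenyl N-isopropylcarbamate F4. Cleavage with DBU and Et2NH in MeCN releases 3,4,6-trimethoxy-2-(trimethylsilyl)phenol F5, which is triflated in the same flask with PhNTf2 to give 7.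

**Step 8.** Ring closure at the hindered, twisted aryl ketone may be incomplete, and the hydroxyquinone anion may be over-oxidised in alkaline, oxygenated methanol (oxidative ring contraction of the Hooker type). The fallback separates ring closure from oxidation; it sets out from 15 and returns at 17. The Claisen condensation is run under argon (NaOMe, MeOH), the mixture is acidified and 16 is isolated with exclusion of air. 16 is then oxidised under buffered, near-neutral conditions with (KSO3)2NO and KH2PO4 in aqueous acetone (Teuber oxidation of a naphthol), a reagent that acts only on the free phenolic ring.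

**Step 10.** Discrimination between the two acetyl groups may be imperfect: the side-chain acetate may be partly lost during methanolysis, or the C2 ester may persist. The fallback avoids 19; it sets out from 18 and goes directly to 20. Equilibrium esterification in acetic acid with catalytic Sc(OTf)3 at room temperature acetylates only the alcohol, because a vinylogous anhydride is not stable in that medium.

## Further compounds

F1 | step 7 | (S)-4-(tert-butyldimethylsilyloxy)-1-(2-hydroxy-3,5,6-trimethoxyphenyl)pentan-1-one | COc1cc(OC)c(O)c(C(=O)CC[C@H](C)O[Si](C)(C)C(C)(C)C)c1OC
F2 | step 7 | 2-[(S)-4-(tert-butyldimethylsilyloxy)pentanoyl]-3,4,6-trimethoxyphenyl trifluoromethanesulfonate | COc1cc(OC)c(OS(=O)(=O)C(F)(F)F)c(C(=O)CC[C@H](C)O[Si](C)(C)C(C)(C)C)c1OC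
F3 | step 2 | 2,4,5-trimethoxyphenyl N-isopropylcarbamate | COc1cc(OC)c(OC(=O)NC(C)C)cc1OC
F4 | step 2 | 3,4,6-trimethoxy-2-(trimethylsilyl)phenyl N-isopropylcarbamate | COc1cc(OC)c(OC(=O)NC(C)C)c([Si](C)(C)C)c1OC
F5 | step 2 | 3,4,6-trimethoxy-2-(trimethylsilyl)phenol | COc1cc(OC)c(O)c([Si](C)(C)C)c1OC
F0 | step 8 | none | none
F0 | step 10 | none | none
A1 | alternative 1 | 3-[(S)-2-acetoxypropyl]-2,5,6-trimethoxynaphthalene-1,4,8-triol | COc1cc(O)c2c(c1OC)c(O)c(C[C@H](C)OC(C)=O)c(OC)c2O
A2 | alternative 1 | 2-[(S)-2-acetoxypropyl]-3-methoxy-1,4-benzoquinone | COC1=C(C[C@H](C)OC(C)=O)C(=O)C=CC1=O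
A3 | alternative 1 | 1,3,4-trimethoxy-1-(trimethylsilyloxy)buta-1,3-diene | COC=C(OC)C=C(OC)O[Si](C)(C)C
A4 | alternative 2 | 3-[(S)-2-(tert-butyldimethylsilyloxy)propyl]-2-ethoxy-5,6,8-trimethoxy-1,4-dihydronaphthalene-1,4-diol (mixture of diastereomers at C1 and C4) | COc1cc(OC)c2c(c1OC)C(O)C(C[C@H](C)O[Si](C)(C)C(C)(C)C)=C(OCC)C2O
A5 | alternative 2 | (4S)-4-(tert-butyldimethylsilyloxy)-1-[2-(2-ethoxy-1-hydroxyprop-2-en-1-yl)-3,5,6-trimethoxyphenyl]-2-methylidenepentan-1-ol (mixture of carbinol diastereomers) | COc1cc(OC)c(C(O)C(OCC)=C)c(C(O)C(=C)C[C@H](C)O[Si](C)(C)C(C)(C)C)c1OC
A6 | alternative 3 | 3-[(S)-2-(tert-butyldimethylsilyloxy)propyl]-4-hydroxy-5,6,8-trimethoxy-2-(triisopropylsilyloxy)naphthalene | COc1cc(OC)c2cc(O[Si](C(C)C)(C(C)C)C(C)C)c(C[C@H](C)O[Si](C)(C)C(C)(C)C)c(O)c2c1OC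
A7 | alternative 3 | 2-diazo-1-(2,4,5-trimethoxyphenyl)ethan-1-one | COc1cc(OC)c(C(=O)C=[N+]=[N-])cc1OC
A8 | alternative 3 | (S)-2-(tert-butyldimethylsilyloxy)-5-(triisopropylsilyloxy)pent-4-yne | CC(C)[Si](OC#CC[C@H](C)O[Si](C)(C)C(C)(C)C)(C(C)C)C(C)C
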